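## The problem

The target joins two bridged bicycles through an ethylene link (a5–a6); its non-hydrogen atoms are numbered here a1 to a27 along the line formula, starting at the exocyclic methylene. The carbocyclic half is a bicyclo[3.2.1]octane made of six-membered ring C (a4, a22–a26) and five-membered ring D (a2, a3, a4, a22, a23), and it holds the ketone a26 beside the quaternary bridgehead a4, the bare one-carbon bridge a22 and the methylene a1=a2. The other half is ring A (a7, a8, a13, a15–a17), whose methyl-bearing quaternary carbons a8 and a13 are spanned by the γ-lactone a10(=O)–O12 and whose a17 carries the acetate. Of the six stereocentres, a4 and a23 are tied together by the bridge and a7, a8, a13 and a17 form a second set; the two methylenes between the sets keep either from steering the other, so their mutual sense must be imposed by reagents on each side. Inside ring A the chain on a7 lies anti to the lactone bridge and syn-axial to the acetate, the more crowded arrangement, which has to be fixed under kinetic control. The exocyclic alkene does not survive strong acid (migration into ring D, cationic skeletal shifts), the acetate and the lactone exclude hydroxide and unselective hydride, and any 2,2-disubstituted 1,3-dione on the way is open to retro-Claisen cleavage. The feature that makes the key step possible is the environment of a4: it is quaternary, α to the ketone a26 and bonded to the bridge methylene a22, so a carbonyl restored at a22 turns a4 into C2 of a 2-alkyl-2-propargylcyclohexane-1,3-dione and ring D into the single bond between the α-carbon a23 and the alkyne carbon a2. The two carbonyls of that dione differ only in which of them becomes a22, so a chiral catalyst choosing between them fixes a4 and a23 in one event.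

## Retrosynthesis

**23 to 20 (no C–C bond cut).** An oxygen is put back on a22: the target 23 is traced through the thiocarbonate 22 and the carbinol 21 to the diketone 20. Compound 20 contains the β,γ-unsaturated ketone (a22, a23, a2=a1) that is the retron of an enol–alkyne cyclisation. Plans that keep a22 as CH2 throughout must instead bring in a4 as a preformed quaternary stereocentre. The forward steps must reduce the strained bridge ketone in preference to a26, and must remove the oxygen through a radical that is given no time to rearrange.

**20 to 19 (cut a2–a23).** This opens ring D and deletes both stereocentres of the core. Compound 19 is a 2-propargyl-2-alkylcyclohexane-1,3-dione whose C2 (a4) is locally prochiral. Cutting a3–a4 or a22–a23 would leave no symmetric ring and no catalytic handle. The forward reaction must select one of two carbonyls that are mirror-related in their surroundings, and must close 5-exo.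

**19 to 17 + 18, and 17 to 15 + 16 (cut a3–a4 and a4–a5).** Both are bonds to C2 of cyclohexane-1,3-dione 16: the first from propargyl bromide 18, the second from reductive alkylation with the aldehyde 15. The obvious neighbour, Michael addition of the dione to acrolein, gives the dione earlier. It would leave ring A to be built on the chiral core, where nothing controls its sense. Attaching a finished, enantiopure ring A makes the catalyst of the key step the only link between the two stereochemical domains, and any shortfall appears as a diastereomer. The price is a key step late in the sequence and a C-alkylation that competes with O-alkylation.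

**15 to 11 (functional-group changes only).** The aldehyde comes from the benzyl ether (14, 13). The acetate comes from the axial alcohol 12, and that from the ketone 11 by hydride delivery to the only open face.

**11 to 9 (cut a7–a8 and O12–a13).** An oxidative radical cyclisation of the Z-alkenyl β-keto ester 9 forms a7–a8, passing through the olefinic ester 10. Acid-induced lactonisation then forms O12–a13. Ionic closures (Michael, alkylation) would place the a7 chain in the less crowded position syn to the lactone. The radical chair places the Z-substituent axial and anti to the axial ester, which is what the target needs. A chiral ester is required because 9 has no other stereocentre. It fixes the absolute sense and is expelled in the lactonisation.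

**9 to 8 + 5, 8 to 6 + 7, 5 to 1 + 2 (cut a15–a16 and a7=a13).** Alkylation of the dianion of keto ester 8 by the Z-allylic bromide 5 forms a15–a16. Ester 8 comes from 8-phenylmenthol 6 and methyl 2-methylacetoacetate 7. Bromide 5 comes through 4 and 3 from a Z-selective olefination of 3-(benzyloxy)propanal 1 with phosphonate 2. All five starting pieces are commercial and achiral except 6.

## Roads not taken

Alternative 1: Oxidative radical closure of ring A as the last ring-forming event. The cut is a7–a8 and O12–a13, made on the Z-alkenyl β-keto tert-butyl ester A1, a substrate that already holds the finished, ketal-protected rings C and D. In the forward step Mn(OAc)3 converts A1 into the a8 radical, which adds 6-endo to a7; Cu(OAc)2 takes the a13 radical to the cation, and the tert-butyl ester closes the lactone with loss of its alkyl group to give the keto lactone A2. One step makes ring A, the lactone and three stereocentres. The catalytic desymmetrisation would sit at the start on a cheap achiral dione, where its selectivity can be measured directly and failure costs little; in that respect this road is better than the chosen one. Its weak points are these: the new stereocentres are insulated from a4 by two methylenes, so A2 should form with its ring-A-inverted diastereomer in about equal amounts; an ester that must leave as a tertiary cation cannot carry an auxiliary; acid cannot be used to turn olefinic by-products into lactone because of the exocyclic methylene; and the ketone a26 needs a ketal. The chosen plan uses the same cyclisation before the core exists, where an auxiliary steers it and acid completes it. Against the late key step it sets a controlled relationship between the two halves and an unprotected a26.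

Alternative 2: Intramolecular Michael closure of ring C. The cut is a23–a24. In the forward step the cyclopentanone A3, which has its ketone at a2 and carries an acryloyl group and a silyloxypropyl chain on a4, forms an enamine under pyrrolidine and acetic acid; its carbon a23 adds to the enone terminus a24 to give the bicyclic dione A4. Here a22 is a methylene from the start, so the three-step removal of an oxygen and its radical risk disappear, and the closure type is robust; on both counts this road is safer than the chosen end-game. Its weak points are these: the Michael step creates nothing at a4, so A3 must already be a single enantiomer with an all-carbon quaternary centre, which needs its own asymmetric synthesis; the ketone at a2 of A4 must later be methylenated beside the ketone a26; and the silyloxypropyl chain means ring A is built afterwards on the chiral core, with the same lack of control as in Alternative 1. Against the safer ring closure the chosen plan sets one catalytic event for a4 and a23 on a dione made in two alkylations, and a ring A finished before the core.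

Alternative 3: Tandem radical bicyclisation of an open-chain keto ester. The cut is a24–a25 and a2–a23. In the forward step Mn(OAc)3 oxidises the α-chloro β-keto ester A5, which carries ring A, an allyl group and a propargyl group all on a4. The a25 radical closes ring C on the allyl terminus, and the a23 radical then closes ring D on the alkyne and leaves the methylene, giving the chloro ester A6. Both carbocyclic rings form in one step, ring A is already in place as in the chosen plan, and no oxygen ever sits on a22. Its weak points are these: a4 in A5 is an open-chain quaternary stereocentre whose three carbon arms (allyl, propargyl, 2-substituted ethyl) are nearly alike, so an enantioselective construction is hard to see; the first closure must go 6-endo, not 5-exo; and A6 carries a chlorine and a methyl ester on a25 that must be removed without touching the acetate, lactone or ketone. This road is shorter in ring-forming steps and longer in clean-up. The chosen plan meets the same difficulty of telling apart the arms of a4, and hands it to a catalyst that chooses between two carbonyls.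

Key step: step 13

Assumption: the auxiliary enantiomer in step 6 and the amine pseudoenantiomer in step 13 that give the sense of induction drawn are each assigned by a test reaction, and the route is written for them.

## Steps

Step 1
Reactants: 1 3-(benzyloxy)propanal; 2 ethyl 2-[bis(2,2,2-trifluoroethoxy)phosphoryl]propanoate
Product: 3 ethyl (Z)-5-(benzyloxy)-2-methylpent-2-enoate
Conditions: KN(SiMe3)2, 18-crown-6, THF, −78 °C
Reagents that add atoms: none
Why: Still–Gennari olefination: the preformed potassium phosphonate adds to the aldehyde and the electron-poor oxaphosphetane collapses before it can equilibrate, so the trisubstituted enoate should form with the ester cis to the chain (Z, the future a7=a13 geometry); no free base is left to eliminate the β-benzyloxy group.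

Step 2
Reactants: 3 ethyl (Z)-5-(benzyloxy)-2-methylpent-2-enoate
Product: 4 (Z)-5-(benzyloxy)-2-methylpent-2-en-1-ol
Conditions: i-Bu2AlH, CH2Cl2, −78 °C
Reagents that add atoms: none
Why: 1,2-Reduction of an α,β-unsaturated ester by a dialkylaluminium hydride at low temperature; the alkene geometry is untouched and the benzyl ether is inert.

Step 3
Reactants: 4 (Z)-5-(benzyloxy)-2-methylpent-2-en-1-ol
Product: 5 benzyl (Z)-5-bromo-4-methylpent-3-en-1-yl ether
Conditions: CBr4, PPh3, CH2Cl2, 0 °C
Reagents that add atoms: carbon tetrabromide, BrC(Br)(Br)Br
Why: Appel bromination through the alkoxyphosphonium ion with SN2 displacement at the primary carbon; at 0 °C and with immediate use the Z-allylic bromide should neither transpose nor isomerise.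

Step 4
Reactants: 6 5-methyl-2-(2-phenylpropan-2-yl)cyclohexan-1-ol [8-phenylmenthol, of the appropriate hand to give 11]; 7 methyl 2-methyl-3-oxobutanoate
Product: 8 8-phenylmenthyl 2-methyl-3-oxobutanoate
Conditions: DMAP (cat.), toluene, reflux, removal of MeOH
Reagents that add atoms: none
Why: DMAP-catalysed transesterification of a β-keto ester, which runs through the acylketene or its equivalent and so accepts a hindered secondary alcohol; distilling off methanol drives it to completion.

Step 5
Reactants: 8 8-phenylmenthyl 2-methyl-3-oxobutanoate; 5 benzyl (Z)-5-bromo-4-methylpent-3-en-1-yl ether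
Product: 9 8-phenylmenthyl (Z)-9-(benzyloxy)-2,6-dimethyl-3-oxonon-6-enoate
Conditions: LiN(i-Pr)2 (2.1 equiv), THF, 0 °C; then 5, −78 to 0 °C
Reagents that add atoms: none
Why: Dianion alkylation of a β-keto ester: the second deprotonation creates the more reactive terminal carbanion (future a16), which displaces the primary allylic bromide and forms a15–a16, while the α-methyl keto ester unit and the Z-alkene stay as they are.

Step 6
Reactants: 9 8-phenylmenthyl (Z)-9-(benzyloxy)-2,6-dimethyl-3-oxonon-6-enoate
Product: 11 (1S,5S,8S)-8-[2-(benzyloxy)ethyl]-1,5-dimethyl-6-oxabicyclo[3.2.1]octane-2,7-dione, via exo-methylene keto ester 10 (not isolated)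
Conditions: Mn(OAc)3·2H2O (2.2 equiv), Cu(OAc)2·H2O (0.5 equiv), AcOH, 20 °C; then CF3CO2H, H2O, CH2Cl2, 40 °C
Reagents that add atoms: water, O
Why: Oxidative free-radical cyclisation of an unsaturated β-keto ester: Mn(OAc)3 forms the a8 radical, which adds 6-endo to a7 through a chair with the ester and the Z-substituent a6 axial and anti, the phenyl group of the ester shielding one face of the radical and so fixing the absolute sense, and Cu(OAc)2 oxidises the a13 radical to the alkene. Aqueous CF3CO2H then protonates the alkene to the a13 cation, the axial ester carbonyl captures it, and hydrolysis of the dialkoxycarbenium ion releases the auxiliary and leaves the γ-lactone (acid-induced lactonisation of an olefinic ester). a7 and a8 are set in the radical step and a13 by the intramolecular capture, which can only occur cis to the carbonyl on a8.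

Step 7
Reactants: 11 (1S,5S,8S)-8-[2-(benzyloxy)ethyl]-1,5-dimethyl-6-oxabicyclo[3.2.1]octane-2,7-dione
Product: 12 (1S,2S,5S,8S)-8-[2-(benzyloxy)ethyl]-2-hydroxy-1,5-dimethyl-6-oxabicyclo[3.2.1]octan-7-one
Conditions: LiBH(s-Bu)3, THF, −78 °C
Reagents that add atoms: none
Why: Reduction of a hindered cyclohexanone by a bulky trialkylborohydride: the axial face of a17 is closed by the syn-axial chain on a7, so hydride should enter from the equatorial side and give the axial alcohol cis to that chain (2S); at −78 °C the ketone reacts well ahead of the lactone.

Step 8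
Reactants: 12 (1S,2S,5S,8S)-8-[2-(benzyloxy)ethyl]-2-hydroxy-1,5-dimethyl-6-oxabicyclo[3.2.1]octan-7-one
Product: 13 (1S,2S,5S,8S)-8-[2-(benzyloxy)ethyl]-1,5-dimethyl-7-oxo-6-oxabicyclo[3.2.1]octan-2-yl acetate
Conditions: Ac2O, DMAP, Et3N, CH2Cl2, 25–40 °C
Reagents that add atoms: acetic anhydride, CC(=O)OC(C)=O
Why: DMAP-catalysed acylation; the acylpyridinium ion is reactive enough for the hindered axial alcohol and nothing else in 12 is nucleophilic.

Step 9
Reactants: 13 (1S,2S,5S,8S)-8-[2-(benzyloxy)ethyl]-1,5-dimethyl-7-oxo-6-oxabicyclo[3.2.1]octan-2-yl acetate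
Product: 14 (1S,2S,5S,8S)-8-(2-hydroxyethyl)-1,5-dimethyl-7-oxo-6-oxabicyclo[3.2.1]octan-2-yl acetate
Conditions: H2 (1 atm), Pd/C, EtOAc, 25 °C
Reagents that add atoms: none
Why: Hydrogenolysis of a benzyl ether over palladium; 13 has no alkene, and the lactone and the acetate are not reduced.

Step 10
Reactants: 14 (1S,2S,5S,8S)-8-(2-hydroxyethyl)-1,5-dimethyl-7-oxo-6-oxabicyclo[3.2.1]octan-2-yl acetate
Product: 15 (1S,2S,5S,8S)-1,5-dimethyl-7-oxo-8-(2-oxoethyl)-6-oxabicyclo[3.2.1]octan-2-yl acetate
Conditions: Dess–Martin periodinane, NaHCO3, CH2Cl2, 0 to 25 °C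
Reagents that add atoms: none
Why: Dess–Martin oxidation of a primary alcohol under buffered, non-basic conditions, which stops at the aldehyde and leaves the acetate in place.

Step 11
Reactants: 15 (1S,2S,5S,8S)-1,5-dimethyl-7-oxo-8-(2-oxoethyl)-6-oxabicyclo[3.2.1]octan-2-yl acetate; 16 cyclohexane-1,3-dione
Product: 17 (1S,2S,5S,8S)-8-[2-(2,6-dioxocyclohexyl)ethyl]-1,5-dimethyl-7-oxo-6-oxabicyclo[3.2.1]octan-2-yl acetate
Conditions: Hantzsch ester (diethyl 2,6-dimethyl-1,4-dihydropyridine-3,5-dicarboxylate), L-proline (20 mol %), CH2Cl2, 25 °C
Reagents that add atoms: none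
Why: Three-component reductive alkylation: proline-catalysed Knoevenagel condensation of the aldehyde with the dione gives the alkylidene dione, which the Hantzsch ester reduces at once by conjugate hydride transfer, so only the mono-C-alkylated dione forms (bond a4–a5) and neither a bis-adduct nor an O-alkyl product can arise.

Step 12
Reactants: 17 (1S,2S,5S,8S)-8-[2-(2,6-dioxocyclohexyl)ethyl]-1,5-dimethyl-7-oxo-6-oxabicyclo[3.2.1]octan-2-yl acetate; 18 3-bromoprop-1-yne (propargyl bromide)
Product: 19 (1S,2S,5S,8S)-8-{2-[2,6-dioxo-1-(prop-2-yn-1-yl)cyclohexyl]ethyl}-1,5-dimethyl-7-oxo-6-oxabicyclo[3.2.1]octan-2-yl acetate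
Conditions: K2CO3, acetone, 50 °C
Reagents that add atoms: none
Why: C-Alkylation of a 2-alkyl-1,3-dione enolate with a reactive propargylic halide (SN2), which creates the quaternary carbon a4 and the bond a3–a4; the enol ether from competing O-alkylation can be hydrolysed back to 17 with dilute acid and returned.

Step 13
Reactants: 19 (1S,2S,5S,8S)-8-{2-[2,6-dioxo-1-(prop-2-yn-1-yl)cyclohexyl]ethyl}-1,5-dimethyl-7-oxo-6-oxabicyclo[3.2.1]octan-2-yl acetate
Product: 20 (1S,2S,5S,8S)-1,5-dimethyl-8-{2-[(1S,5S)-6-methylidene-2,8-dioxobicyclo[3.2.1]octan-1-yl]ethyl}-7-oxo-6-oxabicyclo[3.2.1]octan-2-yl acetate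
Conditions: 9-amino-9-deoxy-epi-quinidine or 9-amino-9-deoxy-epi-quinine (20 mol %, pseudoenantiomer as required to give 20), Cu(MeCN)4PF6 (10 mol %), PhCO2H (30 mol %), toluene, 40 °C, degassed
Reagents that add atoms: none
Why: The primary amine condenses with one carbonyl of the dione, and the enamine, whose double bond runs to the only α-methylene of that carbonyl (a23), attacks the internal carbon a2 of the alkyne held by monovalent copper; protodemetalation of the vinylcopper leaves the exocyclic methylene and hydrolysis returns the amine. The closest known reaction type is the amine and π-acid co-catalysed Conia-ene carbocyclisation of alkynyl ketones, including its desymmetrising enantioselective form with cinchona-derived primary amines, together with 5-exo-dig closures of cyclic enol derivatives onto a propargyl group on the neighbouring quaternary carbon. Ring D closes 5-exo-dig with the propargyl group axial and the enamine double bond inside the forming ring, and ring C is the dione ring itself, now bridged by the carbonyl a22. Because the bridge can only form cis, a4 and a23 are fixed together by the amine's choice between the two carbonyls, which are diastereotopic here but locally mirror-related; ring A lies four bonds away, so the catalyst and not the substrate should decide. The step needs 5-exo over 6-endo closure, which a terminal alkyne under copper activation favours, and reaction at the dione only, which holds because the lactone and the acetate cannot form enamines. A minor isomer would be a diastereomer of 20 and can be removed.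

Step 14
Reactants: 20 (1S,2S,5S,8S)-1,5-dimethyl-8-{2-[(1S,5S)-6-methylidene-2,8-dioxobicyclo[3.2.1]octan-1-yl]ethyl}-7-oxo-6-oxabicyclo[3.2.1]octan-2-yl acetate
Product: 21 (1S,2S,5S,8S)-8-{2-[(1R,5S)-8-hydroxy-6-methylidene-2-oxobicyclo[3.2.1]octan-1-yl]ethyl}-1,5-dimethyl-7-oxo-6-oxabicyclo[3.2.1]octan-2-yl acetate (carbinol a22 of either configuration)
Conditions: NaBH4 (0.35 equiv), MeOH–CH2Cl2, −78 °C
Reagents that add atoms: none
Why: Borohydride reduction that relies on ring strain: the carbonyl on the one-carbon bridge (a22) relieves angle strain on becoming tetrahedral and should add hydride far faster than the six-ring ketone a26 beside the quaternary carbon, so a substoichiometric charge at −78 °C should stop at the mono-alcohol; the new carbinol centre is removed in step 16 and its configuration does not matter.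

Step 15
Reactants: 21 (1S,2S,5S,8S)-8-{2-[(1R,5S)-8-hydroxy-6-methylidene-2-oxobicyclo[3.2.1]octan-1-yl]ethyl}-1,5-dimethyl-7-oxo-6-oxabicyclo[3.2.1]octan-2-yl acetate
Product: 22 (1S,2S,5S,8S)-1,5-dimethyl-8-{2-[(1R,5S)-6-methylidene-2-oxo-8-[(phenoxycarbonothioyl)oxy]bicyclo[3.2.1]octan-1-yl]ethyl}-7-oxo-6-oxabicyclo[3.2.1]octan-2-yl acetate (O-phenyl thiocarbonate of 21 at the a22 oxygen)
Conditions: PhOC(S)Cl, DMAP, pyridine, CH2Cl2, 25 °C
Reagents that add atoms: O-phenyl carbonochloridothioate, S=C(Cl)Oc1ccccc1
Why: DMAP-catalysed thioacylation of a secondary alcohol under amine-base conditions, which avoid the alkoxide that could trigger retro-aldol opening of the β-hydroxy ketone.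

Step 16
Reactants: 22 (1S,2S,5S,8S)-1,5-dimethyl-8-{2-[(1R,5S)-6-methylidene-2-oxo-8-[(phenoxycarbonothioyl)oxy]bicyclo[3.2.1]octan-1-yl]ethyl}-7-oxo-6-oxabicyclo[3.2.1]octan-2-yl acetate
Product: 23 (1S,2S,5S,8S)-1,5-dimethyl-8-{2-[(1S,5R)-6-methylidene-2-oxobicyclo[3.2.1]octan-1-yl]ethyl}-7-oxo-6-oxabicyclo[3.2.1]octan-2-yl acetate (CNP0204681.1)
Conditions: Bu3SnH, AIBN, (PhSe)2 (10 mol %), benzene, 80 °C
Reagents that add atoms: none
Why: Barton–McCombie deoxygenation: the stannyl radical adds to the thiocarbonyl sulfur, β-scission gives the a22 radical and hydrogen transfer completes the methylene bridge. Benzeneselenol formed from the diselenide transfers hydrogen fast enough to forestall a 1,2-acyl shift of this radical onto the a26 carbonyl, and closure onto the exocyclic alkene is ruled out because it would need a bicyclo[2.1.0]pentane unit.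

## Compound list

1 | 3-(benzyloxy)propanal | O=CCCOCc1ccccc1 | starting material
2 | ethyl 2-[bis(2,2,2-trifluoroethoxy)phosphoryl]propanoate | CCOC(=O)C(C)P(=O)(OCC(F)(F)F)OCC(F)(F)F | starting material
3 | ethyl (Z)-5-(benzyloxy)-2-methylpent-2-enoate | CCOC(=O)/C(C)=C\CCOCc1ccccc1 | intermediate
4 | (Z)-5-(benzyloxy)-2-methylpent-2-en-1-ol | OC/C(C)=C\CCOCc1ccccc1 | intermediate
5 | benzyl (Z)-5-bromo-4-methylpent-3-en-1-yl ether | BrC/C(C)=C\CCOCc1ccccc1 | intermediate
6 | 5-methyl-2-(2-phenylpropan-2-yl)cyclohexan-1-ol (enantiopure 8-phenylmenthol; auxiliary stereochemistry not shown here or in 8–10) | CC1CCC(C(C1)O)C(C)(C)c1ccccc1 | starting material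
7 | methyl 2-methyl-3-oxobutanoate | COC(=O)C(C)C(C)=O | starting material
8 | 8-phenylmenthyl 2-methyl-3-oxobutanoate | CC1CCC(C(C1)OC(=O)C(C)C(C)=O)C(C)(C)c1ccccc1 | intermediate
9 | 8-phenylmenthyl (Z)-9-(benzyloxy)-2,6-dimethyl-3-oxonon-6-enoate | CC1CCC(C(C1)OC(=O)C(C)C(=O)CC/C(C)=C\CCOCc1ccccc1)C(C)(C)c1ccccc1 | intermediate
10 | 8-phenylmenthyl (1S,2R)-2-[2-(benzyloxy)ethyl]-1-methyl-3-methylidene-6-oxocyclohexane-1-carboxylate (formed beside its endocyclic double-bond isomer, which converges) | C=C1CCC(=O)[C@@](C)(C(=O)OC2CC(C)CCC2C(C)(C)c2ccccc2)[C@@H]1CCOCc1ccccc1 | intermediate (not isolated)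
11 | (1S,5S,8S)-8-[2-(benzyloxy)ethyl]-1,5-dimethyl-6-oxabicyclo[3.2.1]octane-2,7-dione | C(c1ccccc1)OCC[C@H]1[C@]2(C)C(=O)O[C@@]1(C)CCC2=O | intermediate
12 | (1S,2S,5S,8S)-8-[2-(benzyloxy)ethyl]-2-hydroxy-1,5-dimethyl-6-oxabicyclo[3.2.1]octan-7-one | C(c1ccccc1)OCC[C@H]1[C@]2(C)C(=O)O[C@@]1(C)CC[C@@H]2O | intermediate
13 | (1S,2S,5S,8S)-8-[2-(benzyloxy)ethyl]-1,5-dimethyl-7-oxo-6-oxabicyclo[3.2.1]octan-2-yl acetate | C(c1ccccc1)OCC[C@H]1[C@]2(C)C(=O)O[C@@]1(C)CC[C@@H]2OC(C)=O | intermediate
14 | (1S,2S,5S,8S)-8-(2-hydroxyethyl)-1,5-dimethyl-7-oxo-6-oxabicyclo[3.2.1]octan-2-yl acetate | OCC[C@H]1[C@]2(C)C(=O)O[C@@]1(C)CC[C@@H]2OC(C)=O | intermediate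
15 | (1S,2S,5S,8S)-1,5-dimethyl-7-oxo-8-(2-oxoethyl)-6-oxabicyclo[3.2.1]octan-2-yl acetate | O=CC[C@H]1[C@]2(C)C(=O)O[C@@]1(C)CC[C@@H]2OC(C)=O | intermediate
16 | cyclohexane-1,3-dione | O=C1CCCC(=O)C1 | starting material
17 | (1S,2S,5S,8S)-8-[2-(2,6-dioxocyclohexyl)ethyl]-1,5-dimethyl-7-oxo-6-oxabicyclo[3.2.1]octan-2-yl acetate | O=C1CCCC(=O)C1CC[C@H]2[C@]3(C)C(=O)O[C@@]2(C)CC[C@@H]3OC(C)=O | intermediate
18 | 3-bromoprop-1-yne | C#CCBr | starting material
19 | (1S,2S,5S,8S)-8-{2-[2,6-dioxo-1-(prop-2-yn-1-yl)cyclohexyl]ethyl}-1,5-dimethyl-7-oxo-6-oxabicyclo[3.2.1]octan-2-yl acetate | C#CCC1(CC[C@H]2[C@]3(C)C(=O)O[C@@]2(C)CC[C@@H]3OC(C)=O)C(=O)CCCC1=O | intermediate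
20 | (1S,2S,5S,8S)-1,5-dimethyl-8-{2-[(1S,5S)-6-methylidene-2,8-dioxobicyclo[3.2.1]octan-1-yl]ethyl}-7-oxo-6-oxabicyclo[3.2.1]octan-2-yl acetate | C=C1C[C@]2(CC[C@H]3[C@]4(C)C(=O)O[C@@]3(C)CC[C@@H]4OC(C)=O)C(=O)[C@H]1CCC2=O | intermediate
21 | (1S,2S,5S,8S)-8-{2-[(1R,5S)-8-hydroxy-6-methylidene-2-oxobicyclo[3.2.1]octan-1-yl]ethyl}-1,5-dimethyl-7-oxo-6-oxabicyclo[3.2.1]octan-2-yl acetate (carbinol centre unassigned, removed later) | C=C1C[C@]2(CC[C@H]3[C@]4(C)C(=O)O[C@@]3(C)CC[C@@H]4OC(C)=O)C(O)[C@H]1CCC2=O | intermediate
22 | (1S,2S,5S,8S)-1,5-dimethyl-8-{2-[(1R,5S)-6-methylidene-2-oxo-8-[(phenoxycarbonothioyl)oxy]bicyclo[3.2.1]octan-1-yl]ethyl}-7-oxo-6-oxabicyclo[3.2.1]octan-2-yl acetate (O-phenyl thiocarbonate of 21 at the bridge oxygen) | C=C1C[C@]2(CC[C@H]3[C@]4(C)C(=O)O[C@@]3(C)CC[C@@H]4OC(C)=O)C(OC(=S)Oc5ccccc5)[C@H]1CCC2=O | intermediate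
23 | (1S,2S,5S,8S)-1,5-dimethyl-8-{2-[(1S,5R)-6-methylidene-2-oxobicyclo[3.2.1]octan-1-yl]ethyl}-7-oxo-6-oxabicyclo[3.2.1]octan-2-yl acetate | C=C1C[C@]2(CC[C@H]3[C@]4(C)C(=O)O[C@@]3(C)CC[C@@H]4OC(C)=O)C[C@H]1CCC2=O | target

## Step count and least certain steps

Total: 16 steps. Longest linear sequence: 15 steps (1 to 23 through steps 1–3 and 5–16); step 4 is a one-step side branch.

**Step 13 (key step).** The amine may fail to discriminate between the two carbonyls of the dione, since the groups that distinguish them (propargyl and a 2-substituted ethyl) are of similar size. The enamine may also close 6-endo, or the amine may open the strained β-diketone by retro-Claisen attack once it has formed.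
Fallback, from 19 back to 20: asymmetric transfer hydrogenation of one carbonyl (RuCl(p-cymene)[(S,S)-TsDPEN], HCO2H–Et3N) would give the mono-alcohol F1 together with its epimer at the quaternary carbon F2. The two are diastereomers; the first is carried on and the second is oxidised back to 19 with Dess–Martin periodinane. Double silylation of the carried alcohol (t-BuMe2SiOTf, Et3N) would give the silyl ether–silyl enol ether F3, in which only the carbonyl that becomes a22 is enolised. Ph3PAuCl with AgBF4 in CH2Cl2–MeOH would then close ring D by the known 5-exo-dig addition of a silyl enol ether to an alkyne under monovalent gold and give the silyloxy ketone F4. HF·pyridine would free the alcohol F5, and Dess–Martin oxidation returns the route at 20.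

**Step 6.** Facial shielding by the auxiliary may be incomplete for a Z-alkene. During the acid stage the a13 cation may lose the proton on a7 before the ester captures it, which would erode the a7 configuration. Expulsion of a secondary alkyl group from the dialkoxycarbenium ion may be slow.
Fallback, from 5 back to 12: bromide 5 would alkylate the dianion of tert-butyl 2-methyl-3-oxobutanoate to give the tert-butyl keto ester F6. Mn(OAc)3·2H2O and Cu(OAc)2·H2O in AcOH would cyclise it; the tert-butyl ester captures the a13 cation directly and loses its alkyl group, which should give 11 together with its enantiomer F7. Reduction with an (S)- or (R)-2-methyl-CBS-oxazaborolidine and BH3·SMe2 would then be run as a kinetic resolution, in which the enantiomer whose open equatorial face matches the catalyst should be reduced faster. This would give 12, to be separated from the unreacted enantiomeric ketone, at the cost of at most half of the material.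

**Step 16.** The a22 radical may add to the neighbouring a26 carbonyl and undergo a 1,2-acyl shift, which is favoured because it leads to a tertiary radical in a less strained ring system. Slow C–O scission at the bridging carbon may instead return the alcohol.
Fallback, from 22 back to 23: the a26 ketone would be masked first, 1,2-bis(trimethylsilyloxy)ethane and catalytic Me3SiOTf at −78 to −20 °C converting 22 into the dioxolane thiocarbonate F8. The same tin hydride reduction, now without a carbonyl beside the radical, should give the dioxolane F9, and pyridinium p-toluenesulfonate in wet acetone would release 23.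

**Step 12.** Alkylation on oxygen may compete with alkylation on carbon, because the enolate of a 2-alkyl-1,3-dione is hindered at carbon.
Fallback, from 17 back to 19: alkylation with 2,3-dibromopropene (K2CO3, acetone) would be allowed to go on oxygen, giving the enol ether F10. Heating it in xylene should bring about a Claisen rearrangement to the C-(2-bromoallyl) dione F11, and Bu4NF in DMF would eliminate hydrogen bromide from the vinyl bromide to give the alkyne 19.

## Further compounds

F1 | step 13 | mono-alcohol from reduction of one carbonyl of 19 (quaternary carbon as in 20; carbinol centre unassigned) | C#CC[C@]1(CC[C@H]3[C@]4(C)C(=O)O[C@@]3(C)CC[C@@H]4OC(C)=O)C(=O)CCCC1O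
F2 | step 13 | epimer of F1 at the quaternary carbon | C#CC[C@@]1(CC[C@H]3[C@]4(C)C(=O)O[C@@]3(C)CC[C@@H]4OC(C)=O)C(=O)CCCC1O
F3 | step 13 | tert-butyldimethylsilyl ether and tert-butyldimethylsilyl enol ether of F1 | C#CC[C@]1(CC[C@H]3[C@]4(C)C(=O)O[C@@]3(C)CC[C@@H]4OC(C)=O)C(O[Si](C)(C)C(C)(C)C)=CCCC1O[Si](C)(C)C(C)(C)C
F4 | step 13 | 2-silyloxy-6-methylidene-8-oxobicyclo[3.2.1]octane carrying the ring A chain | C=C1C[C@]2(CC[C@H]3[C@]4(C)C(=O)O[C@@]3(C)CC[C@@H]4OC(C)=O)C(=O)[C@H]1CCC2O[Si](C)(C)C(C)(C)C
F5 | step 13 | 2-hydroxy-6-methylidene-8-oxobicyclo[3.2.1]octane carrying the ring A chain | C=C1C[C@]2(CC[C@H]3[C@]4(C)C(=O)O[C@@]3(C)CC[C@@H]4OC(C)=O)C(=O)[C@H]1CCC2O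
F6 | step 6 | tert-butyl (Z)-9-(benzyloxy)-2,6-dimethyl-3-oxonon-6-enoate | CC(C(=O)CC/C(C)=C\CCOCc1ccccc1)C(=O)OC(C)(C)C
F7 | step 6 | (1R,5R,8R)-8-[2-(benzyloxy)ethyl]-1,5-dimethyl-6-oxabicyclo[3.2.1]octane-2,7-dione | C(c1ccccc1)OCC[C@@H]1[C@@]2(C)C(=O)O[C@]1(C)CCC2=O
F8 | step 16 | ethylene ketal (at a26) of thiocarbonate 22 | C=C1C[C@]2(CC[C@H]3[C@]4(C)C(=O)O[C@@]3(C)CC[C@@H]4OC(C)=O)C(OC(=S)Oc6ccccc6)[C@H]1CCC25OCCO5
F9 | step 16 | ethylene ketal (at a26) of 23 | C=C1C[C@]2(CC[C@H]3[C@]4(C)C(=O)O[C@@]3(C)CC[C@@H]4OC(C)=O)C[C@H]1CCC25OCCO5
F10 | step 12 | 3-(2-bromoallyloxy)cyclohex-2-enone enol ether of 17 | C=C(Br)COC1=C(CC[C@H]2[C@]3(C)C(=O)O[C@@]2(C)CC[C@@H]3OC(C)=O)C(=O)CCC1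
F11 | step 12 | 2-(2-bromoallyl) analogue of 19 | C=C(Br)CC1(CC[C@H]2[C@]3(C)C(=O)O[C@@]2(C)CC[C@@H]3OC(C)=O)C(=O)CCCC1=O
A1 | alternative 1 | Z-alkenyl β-keto tert-butyl ester on the ketal-protected core | C=C1C[C@]2(CC/C=C(/C)CCC(=O)C(C)C(=O)OC(C)(C)C)C[C@H]1CCC23OCCO3
A2 | alternative 1 | 3-oxo ring A lactone with ketal-protected rings C and D | C=C1C[C@]2(CC[C@H]5[C@]4(C)C(=O)O[C@@]5(C)CCC4=O)C[C@H]1CCC23OCCO3
A3 | alternative 2 | 3-acryloyl-3-(3-silyloxypropyl)cyclopentanone | C=CC(=O)[C@]1(CCCO[Si](C)(C)C(C)(C)C)CC(=O)CC1
A4 | alternative 2 | 1-(3-silyloxypropyl)bicyclo[3.2.1]octane-2,6-dione | O=C1C[C@]2(CCCO[Si](C)(C)C(C)(C)C)C[C@H]1CCC2=O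
A5 | alternative 3 | open-chain α-chloro β-keto methyl ester with allyl, propargyl and ring A ethyl groups on a4 | C#CC[C@@](CC=C)(CC[C@H]1[C@]2(C)C(=O)O[C@@]1(C)CC[C@@H]2OC(C)=O)C(=O)C(Cl)C(=O)OC
A6 | alternative 3 | target skeleton bearing chloride and methyl ester on a25 | C=C1C[C@]2(CC[C@H]3[C@]4(C)C(=O)O[C@@]3(C)CC[C@@H]4OC(C)=O)C[C@H]1C[C@](Cl)(C(=O)OC)C2=O
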